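In a one-step world a racemate goes to product with both hands at one rate, and what is left stays at an excess of zero, which is the origin of our scale. The elm run moves off that zero. At 1.33 min of the elm run more right-handed substrate stands, 43%, than left-handed, 12%, so the free catalyst prefers the left-handed one, while the racemization catalyst interconverts the two.

| flask | left-handed substrate | right-handed substrate | partner | free catalyst | precatalyst | remark | time |
|---|---|---|---|---|---|---|---|
| elm | 0.0020 M | 0.0020 M | 5 mM | 0.18 mM | 0.13 mM | run made earlier |  |
| alder | 0.0020 M | 0.0020 M | 5 mM | 0.18 mM | 0.33 mM | run made earlier |  |
| Thursday's | 0.0020 M | 0.0020 M | 5.00 mM | 0.18 mM | 0.40 mM |  | 20 min |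
| Monday's | 0.0020 M | 0.0020 M | 5.00 mM | 0.18 mM | 0.20 mM |  | 20 min |

| run | time / min | right-handed substrate / % | left-handed substrate / % | left-handed product / % |
|---|---|---|---|---|
| elm | 1.33 | 43 | 12 | 25 |
| elm | 4.00 | 19 | 8 | 35 |
| elm | 6.00 | 18 | 9 | 42 |
| elm | 10.0 | 5 | 3 | 45 |
| alder | 2.50 | 22 | 12 | 32 |
| alder | 5.00 | 12 | 0 | 40 |
| alder | 8.00 | 3 | 3 | 46 |
| alder | 10.0 | 6 | 5 | 46 |

(scatter of a reading: 2 percentage points)

- free catalyst is single-handed; left-handed substrate and right-handed substrate are mirror images of each other, charged as a racemate, each of them at the stated concentration
- what was read earlier has a scatter of 2 percentage points, one standard deviation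
- reactions considered so far: partner + free catalyst + left-handed substrate -> free catalyst + left-handed product; partner + free catalyst + right-handed substrate -> free catalyst + right-handed product; left-handed substrate + racemization catalyst <-> right-handed substrate + racemization catalyst; left-handed product <-> right-handed product; partner + precatalyst -> racemization catalyst + spent reagent
- an excess is below zero if the other one leads

* the winner by excess of right-handed substrate over left-handed substrate among what is left of the two; "neither" if no more than 2 percentage points parts them (Thursday's / Monday's / neither)
* excess of right-handed substrate over left-handed substrate among what is left of the two at the end, Thursday's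
* excess of right-handed substrate over left-handed substrate among what is left of the two at the end, Monday's

Treat each loss as pseudo-first-order and write both down: the amount of substrate cancels, and the excess comes to rest near (difference of the two loss rates) / (4 × racemization rate). The difference goes with free catalyst times partner, the racemization rate with racemization catalyst, so the excess is a gain times partner per racemization catalyst.

Now we turn the settings by hand. Time: each substrate molecule takes one partner, so by 20 min we put partner at its spare amount, the charge less both substrates less the precatalyst, which takes one partner on activation. Partner: that spare amount is 0.600 mM in Thursday's flask and 0.800 mM in Monday's. Precatalyst: it counts in both places, lowering the spare partner and raising the racemization catalyst. Spare partner over precatalyst gives 1.50 for Thursday's, our spare ratio, and 4.00 for Monday's. Free catalyst: equal in both, it enters the gain.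

The gain we read from the elm run at 4.00 min and 6.00 min. The excess there, from the two readings pooled, reads 37.0%, with 27.0% of substrate left at 4.00 min. If we take the precatalyst of the elm run as activated, partner per precatalyst there comes to 15.0, so the gain is about 0.0247, a reading from percentages that carry a scatter of 2 percentage points. We therefore expect 3.70% for Thursday's and 9.88% for Monday's, which puts Monday's ahead by 6.2 points.

The forecast gives lower figures than ours, 3% and 8%, with Monday's ahead: “Monday's wins, though narrowly given the uncertainty.”

Thursday's flask gives 5.28% and Monday's 13.3%, so Monday's leads.

    partner + free catalyst + left-handed substrate → free catalyst + left-handed product (k = 34800 L² mol⁻² s⁻¹)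
    partner + free catalyst + right-handed substrate → free catalyst + right-handed product (k = 2120 L² mol⁻² s⁻¹)
    left-handed substrate + racemization catalyst ⇌ right-handed substrate + racemization catalyst, rate k3*[racemization catalyst]*[left-handed substrate] forward; the back reaction follows from the equilibrium constant (k = 47.6 L mol⁻¹ s⁻¹)
    left-handed product ⇌ right-handed product (k = 0.0547 s⁻¹)
    partner + precatalyst → racemization catalyst + spent reagent (k = 2.82 L mol⁻¹ s⁻¹)

At 20.0 min partner stands at 13% of its charge in Thursday's flask and 17% in Monday's. The two excesses differ by a factor of 2.52, the two spare ratios by 2.67. For a neighbour of Monday's charged with 1.30 mM of partner, the spare ratio comes to −14.5, below zero, so that charge falls short of both substrates and the precatalyst together. At 20.0 min that neighbour's partner, the limiting reagent, stands at 0% and its excess at 0.121%.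

The readings are calculated with constants of no real substance, and the scatter is random.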